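Open a ledger on Q, the limiting reagent, down to 0.2% in the larch flask by 5.00 h, and post each mole to one of two accounts: the route that uses G, or the other route.

in all of them: Q 0.80 M

| flask | J | G | remark | time |
|---|---|---|---|---|
| larch | 0.80 M | 0.80 M | the very flask that is asked about, followed so far |  |
| birch | 0.80 M | 1.6 M | run made earlier |  |
| flask | 0.800 M | 0.800 M |  | 12 h |

| run | time / h | Z / % | Q / % |
|---|---|---|---|
| larch | 0.167 | 7.8 | 72.2 |
| larch | 0.333 | 10.9 | 53.8 |
| larch | 0.500 | 12.3 | 40.6 |
| larch | 0.833 | 12.5 | 24.5 |
| larch | 1.50 | 11.8 | 10.1 |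
| larch | 3.00 | 10.1 | 1.2 |
| larch | 5.00 | 10.7 | 0.2 |
| birch | 0.167 | 7.4 | 58.4 |
| birch | 0.333 | 9.3 | 35.7 |
| birch | 0.667 | 8.4 | 14.4 |
| birch | 1.33 | 6.6 | 2.8 |
| birch | 2.50 | 5.9 | 0.5 |
| birch | 4.00 | 5.8 | 0 |
| birch | 8.00 | 5.6 | 0 |

(scatter of a reading: 0.3 percentage points)

- the earlier runs were read with a standard deviation of 0.3 percentage points

1. the moment within 12 h at which there is most Z
2. the amount of Z, in percent of the Q charged, at that time

Take first-order rates from the first readings: larch loses Q at 1.95 /h, birch, with twice the G, at 3.22 /h. If the G route scales with G, it takes 1.27 /h in larch and the other route 0.680 /h, a branching ratio of 1.87. Your quantity is the off-G share, the part of the charged Q that escapes G. G falls as it is used, so go round twice: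

first round: 1 / (1 + ratio) = 34.9%

second round: 1 / (1 + ratio × mean G left), with G ending at the first-round share = 44.3%

Late Z in larch, 10.1% and 10.7%, is then 23.5% of that share. In birch the same reckoning gives a share of 25.0%, hence Z of 5.88%, against a reading of 5.8%. The late larch readings lie below the readings 12.3% and 12.5%, so you place the maximum early, between 0.500 h and 0.833 h, with the highest reading at 12.5%.

The forecast gave 12.7% at 0.7 h, holding that “the early maximum should stand”.

The flask gives 12.5% at 0.663 h.

    Q + G → L (k = 0.0295 /M/min)
    Z ⇌ E (K = 3.00, k = 0.0465 /min)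
    J + D → Z (k = 70.4 /M/min)
    Q ⇌ D + X (K = 0.0230 M, k = 0.0116 /min)

By 12.0 h L stands at 57.7% of the Q charged, while your ledger posted 55.7% to the G route.

With 0.20 M of G the ratio is 0.467. The first round posts more Q to G than the G charged, so for the second round you assume that G falls to nil, and the share comes to 81.1%, hence Z of 19.1%. That neighbour computes to 20.0% of Z at 12.0 h, with L at 20.1% of the Q charged and 19.5% of its G still there.

The data are simulated for substances that don't exist.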